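**Retrosynthetic overview**
1. The target is read as a (1S,2S,5S,6S)-2,6-diaryl-3,7-dioxabicyclo[3.3.0]octane with both aryl groups endo, whose C2 aryl is C5 of a cis-(2S,3S)-2-guaiacyl-3-(hydroxymethyl)-7-methoxy-2,3-dihydrobenzofuran. The last C–C disconnection is furofuran C2–benzofuran C5: an aryllithium adds to an endo-aryl γ-lactone and the lactol is reduced by hydride from the exo face.
2. The strategy rests on benzofuran C3: it is bonded to the benzo carbon C3a and carries a one-carbon oxygenated arm cis to the C2 aryl. That is the outcome of a 1,2-shift of C4a from the C4 carbonyl to C3 in a 3-diazoflavanone, with C4 becoming the arm (photochemical Wolff contraction of the pyranone to the dihydrofuran).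
3. The diazo ketone comes from a (2S)-flavanone, made by asymmetric conjugate arylation of 6-bromo-8-methoxychromone and then diazo transfer at C3. The bromine on ring B (the benzo ring) is the later coupling handle; ring C is the guaiacyl ring on C2.
4. The lactone partner keeps a butenolide ring as its lactone: tandem dithiane conjugate addition/hydroxymethylation on a menthyloxybutenolide, ketone unmasking, hemiketal closure and exo-face silane reduction give the first tetrahydrofuran ring with its aryl endo.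
5. Ring order: pyranone (chromone), then dihydrofuran by contraction; lactone, first tetrahydrofuran ring, then the second tetrahydrofuran ring at the fragment union; deprotection last.

Key step: step 5

Assumption: in step 3 the ligand antipode that gives the 2S flavanone is used; (R)-t-BuPyOX is written by analogy with the sense known for cyclic enones and would be swapped for (S) if the first run gives 2R.
Assumption: (5R)-5-(l-menthyloxy)furan-2(5H)-one is taken as a purchasable reagent.

**Route**

Step 1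
Reactants: 1 2'-hydroxy-3'-methoxyacetophenone
Product: 2 1-(5-bromo-2-hydroxy-3-methoxyphenyl)ethanone
Conditions: NBS (1.05 equiv), MeCN, 0 °C → rt
Reagents that add atoms: N-bromosuccinimide, O=C1CCC(=O)N1Br
Why: Electrophilic aromatic bromination, in which the phenol directs to its free para position (both ortho positions are substituted) and NBS in MeCN avoids α-bromination of the ketone.

Step 2
Reactants: 2 1-(5-bromo-2-hydroxy-3-methoxyphenyl)ethanone
Product: 4 6-bromo-8-methoxy-4H-chromen-4-one, via enaminone 3 (not isolated)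
Conditions: Me2NCH(OMe)2, PhMe, 100 °C; then conc. HCl, CH2Cl2, 40 °C
Reagents that add atoms: N,N-dimethylformamide dimethyl acetal, COC(OC)N(C)C
Why: Standard chromone synthesis: condensation of the methyl ketone with the amide acetal gives the enaminone, and acid promotes conjugate addition of the phenol with loss of dimethylamine.

Step 3
Reactants: 4 6-bromo-8-methoxy-4H-chromen-4-one; 5 [4-(benzyloxy)-3-methoxyphenyl]boronic acid
Product: 6 (2S)-2-[4-(benzyloxy)-3-methoxyphenyl]-6-bromo-8-methoxy-2,3-dihydro-4H-chromen-4-one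
Conditions: Pd(OCOCF3)2 (5 mol%), (R)-t-BuPyOX (6 mol%), NH4PF6 (30 mol%), H2O (5 equiv), ClCH2CH2Cl, 60 °C
Reagents that add atoms: none
Why: Asymmetric conjugate addition of an arylboronic acid to a chromone under cationic divalent palladium/pyridine–oxazoline catalysis, in which the ligand fixes the face of aryl transfer to C2 (2S) and, since no zerovalent palladium is generated, the aryl bromide should survive.

Step 4
Reactants: 6 (2S)-2-[4-(benzyloxy)-3-methoxyphenyl]-6-bromo-8-methoxy-2,3-dihydro-4H-chromen-4-one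
Product: 8 (2R)-2-[4-(benzyloxy)-3-methoxyphenyl]-6-bromo-3-diazo-8-methoxy-2,3-dihydro-4H-chromen-4-one (spatially as 6; R only by CIP priority), via 3-trifluoroacetylflavanone 7 (not isolated)
Conditions: LiN(SiMe3)2, THF, −78 °C; CF3CO2CH2CF3, −78 °C; aq NH4Cl; then 4-AcNHC6H4SO2N3, Et3N, H2O (1 equiv), MeCN, 0 °C → rt
Reagents that add atoms: 4-acetamidobenzenesulfonyl azide, CC(=O)Nc1ccc(cc1)S(=O)(=O)N=[N+]=[N-]
Why: Detrifluoroacetylative (Regitz-type) diazo transfer, in which the kinetic C3 lithium enolate is C-acylated at −78 °C and the activated 1,3-diketone then takes N2 from the sulfonyl azide while passing its trifluoroacetyl group to the sulfonamide nitrogen, the low temperature and short base contact being meant to keep the enolate from β-eliminating the ring B phenoxide so that C2 is retained.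

Step 5
Reactants: 8 (2R)-2-[4-(benzyloxy)-3-methoxyphenyl]-6-bromo-3-diazo-8-methoxy-2,3-dihydro-4H-chromen-4-one
Product: 11 methyl (2S,3R)-2-[4-(benzyloxy)-3-methoxyphenyl]-5-bromo-7-methoxy-2,3-dihydro-1-benzofuran-3-carboxylate (2,3-cis), via ketene 9 (not isolated), via ester enol 10 (not isolated)
Conditions: hν (365 nm), MeOH/THF (4:1), −40 °C; evaporation without base
Reagents that add atoms: methanol, CO
Why: Photochemical Wolff rearrangement: excitation of the diazo ketone, which the ring holds s-Z, expels N2 with concerted 1,2-shift of the ring B carbon C4a from the C4 carbonyl carbon to C3, giving ketene 9. The closest known reaction type is the photo-Wolff ring contraction of six-membered cyclic 2-diazo ketones to five-membered ring carboxylates (for example 2-diazo-1-tetralones to indane-1-carboxylates). The dihydrofuran ring is not closed by cyclisation but arises by contraction of the pyranone through this shift, which forms the C3–C3a bond; C2 and its bond to O1 are untouched, so the flavanone configuration is carried over as 2S. Methanol adds to the ketene to give ester enol 10, and C3 is protonated on the face away from the neighbouring C2 aryl group, which places the ester cis to that aryl (3R). The step needs rearrangement in preference to carbene chemistry (1,2-hydride shift to the flavone, O–H insertion), which the concerted s-Z pathway should secure, and kinetic instead of thermodynamic control at C3, for which neutral methanol, low temperature and a base-free work-up are chosen; 365 nm light is not absorbed by the aryl bromide.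

Step 6
Reactants: 11 methyl (2S,3R)-2-[4-(benzyloxy)-3-methoxyphenyl]-5-bromo-7-methoxy-2,3-dihydro-1-benzofuran-3-carboxylate
Product: 12 [(2S,3S)-2-[4-(benzyloxy)-3-methoxyphenyl]-5-bromo-7-methoxy-2,3-dihydro-1-benzofuran-3-yl]methanol (2,3-cis; S at C3 only by CIP priority)
Conditions: i-Bu2AlH (3 equiv), CH2Cl2, −78 → −20 °C; aq KNaC4H4O6
Reagents that add atoms: none
Why: Ester-to-alcohol reduction with a Lewis-acidic, non-basic hydride at low temperature, so that the acidic C3–H is not epimerised and the aryl bromide and benzyl ether are left alone.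

Step 7
Reactants: 12 [(2S,3S)-2-[4-(benzyloxy)-3-methoxyphenyl]-5-bromo-7-methoxy-2,3-dihydro-1-benzofuran-3-yl]methanol
Product: 13 {[(2S,3S)-2-[4-(benzyloxy)-3-methoxyphenyl]-5-bromo-7-methoxy-2,3-dihydro-1-benzofuran-3-yl]methoxy}(tert-butyl)dimethylsilane
Conditions: TBSCl, imidazole, DMF, 0 °C → rt
Reagents that add atoms: tert-butyldimethylsilyl chloride, CC(C)(C)[Si](C)(C)Cl
Why: Silylation of the primary alcohol gives an ether that tolerates bromine–lithium exchange and is later removed with fluoride instead of hydrogenolysis.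

Step 8
Reactants: 14 4-(benzyloxy)-3-methoxybenzaldehyde
Product: 15 2-[4-(benzyloxy)-3-methoxyphenyl]-1,3-dithiane
Conditions: HS(CH2)3SH, BF3·OEt2 (10 mol%), CH2Cl2, 0 °C → rt
Reagents that add atoms: propane-1,3-dithiol, SCCCS
Why: Lewis-acid-catalysed dithioacetalisation turns the aldehyde carbon into an acyl anion equivalent (umpolung).

Step 9
Reactants: 15 2-[4-(benzyloxy)-3-methoxyphenyl]-1,3-dithiane; 16 (5R)-5-{[(1R,2S,5R)-2-isopropyl-5-methylcyclohexyl]oxy}furan-2(5H)-one
Product: 19 (3S,4R,5R)-4-{2-[4-(benzyloxy)-3-methoxyphenyl]-1,3-dithian-2-yl}-3-(hydroxymethyl)-5-{[(1R,2S,5R)-2-isopropyl-5-methylcyclohexyl]oxy}dihydrofuran-2(3H)-one, via 2-lithiodithiane 17 (not isolated), via lithium lactone enolate 18 (not isolated)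
Conditions: n-BuLi, THF, −78 → −30 °C; 16, −78 °C; CH2O (monomeric, THF solution), −78 °C; aq NH4Cl
Reagents that add atoms: formaldehyde, C=O
Why: Tandem conjugate addition–aldol on a γ-alkoxybutenolide, in which the lithiated dithiane adds to C4 anti to the C5 menthyloxy group and the lactone enolate takes up formaldehyde anti to the new C4 substituent, which fixes C3 as S (the centre that later controls the bicycle).

Step 10
Reactants: 19 (3S,4R,5R)-4-{2-[4-(benzyloxy)-3-methoxyphenyl]-1,3-dithian-2-yl}-3-(hydroxymethyl)-5-(menthyloxy)dihydrofuran-2(3H)-one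
Product: 20 (3S,4R)-4-{2-[4-(benzyloxy)-3-methoxyphenyl]-1,3-dithian-2-yl}-3-(hydroxymethyl)dihydrofuran-2(3H)-one
Conditions: NaBH4, KOH, MeOH/H2O, 0 °C → rt; then 2 M HCl to pH 2
Reagents that add atoms: none
Why: Hydroxide opens the pseudo-ester to the aldehyde carboxylate with loss of menthol, borohydride reduces the aldehyde and acidification relactonises onto the new primary alcohol, the centre α to the carboxylate staying untouched (any epimerisation at C4 is harmless because C4 is reset in step 11).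

Step 11
Reactants: 20 (3S,4R)-4-{2-[4-(benzyloxy)-3-methoxyphenyl]-1,3-dithian-2-yl}-3-(hydroxymethyl)dihydrofuran-2(3H)-one
Product: 22 (1S,5S)-6-[4-(benzyloxy)-3-methoxyphenyl]-6-hydroxy-3,7-dioxabicyclo[3.3.0]octan-2-one (hemiketal, anomer mixture), via trans keto alcohol 21 (not isolated)
Conditions: PhI(OCOCF3)2, MeCN/H2O (9:1), 0 °C; then Et3N (0.2 equiv), CH2Cl2, rt
Reagents that add atoms: water, O
Why: Oxidative dithiane hydrolysis unmasks the aryl ketone, whose α-carbon epimerises under mild base far faster than the lactone α-carbon, and only the cis isomer can close the five-membered hemiketal (5-exo-trig addition of the hydroxyl to the ketone), which drains the equilibrium into the cis-fused bicycle.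

Step 12
Reactants: 22 (1S,5S)-6-[4-(benzyloxy)-3-methoxyphenyl]-6-hydroxy-3,7-dioxabicyclo[3.3.0]octan-2-one
Product: 23 (1S,5S,6S)-6-[4-(benzyloxy)-3-methoxyphenyl]-3,7-dioxabicyclo[3.3.0]octan-2-one (aryl endo)
Conditions: Et3SiH (3 equiv), BF3·OEt2 (2 equiv), CH2Cl2, −78 → −30 °C
Reagents that add atoms: none
Why: Ionic hydrogenation, in which BF3 ionises the hemiketal to the aryl-stabilised oxocarbenium ion and the silane delivers hydride to the convex (exo) face of the cis-fused bicycle, leaving the aryl group endo (6S).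

Step 13
Reactants: 13 {[(2S,3S)-2-[4-(benzyloxy)-3-methoxyphenyl]-5-bromo-7-methoxy-2,3-dihydro-1-benzofuran-3-yl]methoxy}(tert-butyl)dimethylsilane; 23 (1S,5S,6S)-6-[4-(benzyloxy)-3-methoxyphenyl]-3,7-dioxabicyclo[3.3.0]octan-2-one
Product: 25 (1S,5S,6S)-6-[4-(benzyloxy)-3-methoxyphenyl]-2-[(2S,3S)-2-[4-(benzyloxy)-3-methoxyphenyl]-3-{[(tert-butyldimethylsilyl)oxy]methyl}-7-methoxy-2,3-dihydro-1-benzofuran-5-yl]-3,7-dioxabicyclo[3.3.0]octan-2-ol (lactol, anomer mixture), via aryllithium 24 (not isolated)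
Conditions: n-BuLi (1.05 equiv), THF, −78 °C; then 23, −78 °C; aq NH4Cl
Reagents that add atoms: none
Why: Bromine–lithium exchange followed by addition of the aryllithium to the γ-lactone carbonyl, where the tetrahedral lithium alkoxide does not collapse at −78 °C, so a single addition gives the hemiketal.

Step 14
Reactants: 25 the lactol from step 13
Product: 26 (1S,2S,5S,6S)-6-[4-(benzyloxy)-3-methoxyphenyl]-2-[(2S,3S)-2-[4-(benzyloxy)-3-methoxyphenyl]-3-{[(tert-butyldimethylsilyl)oxy]methyl}-7-methoxy-2,3-dihydro-1-benzofuran-5-yl]-3,7-dioxabicyclo[3.3.0]octane (both aryl groups endo)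
Conditions: Et3SiH (5 equiv), BF3·OEt2 (2 equiv), CH2Cl2, −78 °C; Et3N quench at −78 °C
Reagents that add atoms: none
Why: Ionic hydrogenation of the aryl hemiketal as in step 12, with hydride entering the oxocarbenium ion from the exo face (the concave face is further shielded by the endo aryl at C6), so the new aryl at C2 ends up endo (2S).

Step 15
Reactants: 26 the silyl ether from step 14
Product: 27 [(2S,3S)-2-[4-(benzyloxy)-3-methoxyphenyl]-5-{(1S,2S,5S,6S)-6-[4-(benzyloxy)-3-methoxyphenyl]-3,7-dioxabicyclo[3.3.0]octan-2-yl}-7-methoxy-2,3-dihydro-1-benzofuran-3-yl]methanol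
Conditions: Bu4NF, AcOH, THF, 0 °C → rt
Reagents that add atoms: none
Why: Fluoride cleavage of the primary silyl ether, buffered with acetic acid so that no basic alkoxide is exposed to the benzylic ethers.

Step 16
Reactants: 27 the bis(benzyl ether) from step 15
Product: 28 CNP0303197.1, 4-[(1S,2S,5S,6S)-6-[(2S,3S)-2-(4-hydroxy-3-methoxyphenyl)-3-(hydroxymethyl)-7-methoxy-2,3-dihydro-1-benzofuran-5-yl]-3,7-dioxabicyclo[3.3.0]octan-2-yl]-2-methoxyphenol
Conditions: H2 (1 atm), 10% Pd/C, EtOAc, rt, stopped after uptake of 2 equiv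
Reagents that add atoms: none
Why: Hydrogenolysis of the two aryl benzyl ethers over zerovalent palladium on carbon, which should be much faster than cleavage of the cyclic benzylic C–O bonds of the furofuran and dihydrobenzofuran under neutral conditions.

**Compound list**
1 | 2'-hydroxy-3'-methoxyacetophenone | CC(=O)c1cccc(OC)c1O | starting material
2 | 1-(5-bromo-2-hydroxy-3-methoxyphenyl)ethanone | CC(=O)c1cc(Br)cc(OC)c1O | intermediate
3 | (E)-1-(5-bromo-2-hydroxy-3-methoxyphenyl)-3-(dimethylamino)prop-2-en-1-one | CN(C)/C=C/C(=O)c1cc(Br)cc(OC)c1O | intermediate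
4 | 6-bromo-8-methoxy-4H-chromen-4-one | COc1cc(Br)cc2c(=O)ccoc12 | intermediate
5 | [4-(benzyloxy)-3-methoxyphenyl]boronic acid | COc1cc(B(O)O)ccc1OCc1ccccc1 | starting material
6 | (2S)-2-[4-(benzyloxy)-3-methoxyphenyl]-6-bromo-8-methoxy-2,3-dihydro-4H-chromen-4-one | COc1cc(Br)cc2C(=O)C[C@@H](c3ccc(OCc4ccccc4)c(OC)c3)Oc12 | intermediate
7 | (2S)-2-[4-(benzyloxy)-3-methoxyphenyl]-6-bromo-8-methoxy-3-(trifluoroacetyl)-2,3-dihydro-4H-chromen-4-one (C3 epimers/enol) | COc1cc(Br)cc2C(=O)C(C(=O)C(F)(F)F)[C@@H](c3ccc(OCc4ccccc4)c(OC)c3)Oc12 | intermediate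
8 | (2R)-2-[4-(benzyloxy)-3-methoxyphenyl]-6-bromo-3-diazo-8-methoxy-2,3-dihydro-4H-chromen-4-one | COc1cc(Br)cc2C(=O)C(=[N+]=[N-])[C@@H](c3ccc(OCc4ccccc4)c(OC)c3)Oc12 | intermediate
9 | ketene: (2R)-2-[4-(benzyloxy)-3-methoxyphenyl]-5-bromo-7-methoxy-3-(oxomethylidene)-2,3-dihydro-1-benzofuran (C2 spatially as in 8) | COc1cc(Br)cc2C(=C=O)[C@@H](c3ccc(OCc4ccccc4)c(OC)c3)Oc12 | intermediate
10 | ester enol: [2-aryl-5-bromo-7-methoxy-1-benzofuran-3(2H)-ylidene](methoxy)methanol (C2 spatially as in 8) | COc1cc(Br)cc2C(=C(O)OC)[C@@H](c3ccc(OCc4ccccc4)c(OC)c3)Oc12 | intermediate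
11 | methyl (2S,3R)-2-[4-(benzyloxy)-3-methoxyphenyl]-5-bromo-7-methoxy-2,3-dihydro-1-benzofuran-3-carboxylate (cis) | COc1cc(Br)cc2[C@@H](C(=O)OC)[C@@H](c3ccc(OCc4ccccc4)c(OC)c3)Oc12 | intermediate
12 | [(2S,3S)-2-[4-(benzyloxy)-3-methoxyphenyl]-5-bromo-7-methoxy-2,3-dihydro-1-benzofuran-3-yl]methanol (cis) | COc1cc(Br)cc2[C@@H](CO)[C@@H](c3ccc(OCc4ccccc4)c(OC)c3)Oc12 | intermediate
13 | tert-butyldimethylsilyl ether of 12 | COc1cc(Br)cc2[C@@H](CO[Si](C)(C)C(C)(C)C)[C@@H](c3ccc(OCc4ccccc4)c(OC)c3)Oc12 | intermediate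
14 | 4-(benzyloxy)-3-methoxybenzaldehyde | COc1cc(C=O)ccc1OCc1ccccc1 | starting material
15 | 2-[4-(benzyloxy)-3-methoxyphenyl]-1,3-dithiane | COc1cc(C2SCCCS2)ccc1OCc1ccccc1 | intermediate
16 | (5R)-5-{[(1R,2S,5R)-2-isopropyl-5-methylcyclohexyl]oxy}furan-2(5H)-one | O=C1C=C[C@H](O[C@@H]2C[C@H](C)CC[C@H]2C(C)C)O1 | starting material
17 | 2-lithio-2-[4-(benzyloxy)-3-methoxyphenyl]-1,3-dithiane | COc1cc(C2([Li])SCCCS2)ccc1OCc1ccccc1 | intermediate
18 | lithium enolate of (4R,5R)-4-(2-aryl-1,3-dithian-2-yl)-5-(menthyloxy)dihydrofuran-2(3H)-one | [Li]OC1=C[C@@H](C2(c3ccc(OCc4ccccc4)c(OC)c3)SCCCS2)[C@H](O[C@@H]2C[C@H](C)CC[C@H]2C(C)C)O1 | intermediate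
19 | (3S,4R,5R)-4-{2-[4-(benzyloxy)-3-methoxyphenyl]-1,3-dithian-2-yl}-3-(hydroxymethyl)-5-(l-menthyloxy)dihydrofuran-2(3H)-one (all trans) | O=C1O[C@@H](O[C@@H]2C[C@H](C)CC[C@H]2C(C)C)[C@H](C2(c3ccc(OCc4ccccc4)c(OC)c3)SCCCS2)[C@H]1CO | intermediate
20 | (3S,4R)-4-{2-[4-(benzyloxy)-3-methoxyphenyl]-1,3-dithian-2-yl}-3-(hydroxymethyl)dihydrofuran-2(3H)-one (trans) | O=C1OC[C@H](C2(c3ccc(OCc4ccccc4)c(OC)c3)SCCCS2)[C@H]1CO | intermediate
21 | (3S,4R)-4-[4-(benzyloxy)-3-methoxybenzoyl]-3-(hydroxymethyl)dihydrofuran-2(3H)-one (trans) | O=C1OC[C@H](C(=O)c2ccc(OCc3ccccc3)c(OC)c2)[C@H]1CO | intermediate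
22 | (1S,5S)-6-[4-(benzyloxy)-3-methoxyphenyl]-6-hydroxy-3,7-dioxabicyclo[3.3.0]octan-2-one (cis-fused, C6 anomers) | COc1cc(C2(O)OC[C@@H]3[C@H]2COC3=O)ccc1OCc1ccccc1 | intermediate
23 | (1S,5S,6S)-6-[4-(benzyloxy)-3-methoxyphenyl]-3,7-dioxabicyclo[3.3.0]octan-2-one (aryl endo) | COc1cc([C@H]2OC[C@@H]3[C@H]2COC3=O)ccc1OCc1ccccc1 | intermediate
24 | aryllithium from 13 (Li at benzofuran C5) | COc1cc([Li])cc2[C@@H](CO[Si](C)(C)C(C)(C)C)[C@@H](c3ccc(OCc4ccccc4)c(OC)c3)Oc12 | intermediate
25 | lactol: (1S,5S,6S)-6-aryl-2-(benzofuran-5-yl)-3,7-dioxabicyclo[3.3.0]octan-2-ol, C2 anomers | COc1cc([C@H]2OC[C@@H]3[C@H]2COC3(O)c2cc(OC)c3c(c2)[C@@H](CO[Si](C)(C)C(C)(C)C)[C@@H](c2ccc(OCc4ccccc4)c(OC)c2)O3)ccc1OCc1ccccc1 | intermediate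
26 | (1S,2S,5S,6S)-2,6-diaryl-3,7-dioxabicyclo[3.3.0]octane, both aryl endo, silyl and benzyl protected | COc1cc([C@H]2OC[C@@H]3[C@H]2CO[C@@H]3c2cc(OC)c3c(c2)[C@@H](CO[Si](C)(C)C(C)(C)C)[C@@H](c2ccc(OCc4ccccc4)c(OC)c2)O3)ccc1OCc1ccccc1 | intermediate
27 | bis(benzyl ether) of the target with free primary alcohol | COc1cc([C@H]2OC[C@@H]3[C@H]2CO[C@@H]3c2cc(OC)c3c(c2)[C@@H](CO)[C@@H](c2ccc(OCc4ccccc4)c(OC)c2)O3)ccc1OCc1ccccc1 | intermediate
28 | CNP0303197.1 | COc1cc([C@H]2OC[C@@H]3[C@H]2CO[C@@H]3c2cc(OC)c3c(c2)[C@@H](CO)[C@@H](c2ccc(O)c(OC)c2)O3)ccc1O | target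

**Count**
Total steps: 16. Longest linear sequence: 11 steps (steps 1–7 and 13–16); the lactone branch (steps 8–12) is 5 steps and joins at step 13.

**Steps most likely to fail**

Step 5 (Wolff ring contraction). What may go wrong: protonation of ester enol 10 on the aryl face, or enolisation of the ester afterwards, erodes the cis ratio towards the more stable trans isomer; carbene O–H insertion or 1,2-hydride shift competes with the rearrangement. Fallback (carbenoid C–H insertion in place of ring contraction), setting out from phenol 2 and returning at ester 11: phenol 2 would be etherified with purchasable 4-(benzyloxy)-3-methoxybenzyl alcohol under Mitsunobu conditions (PPh3, DIAD, THF) to give 1-[2-{[4-(benzyloxy)-3-methoxyphenyl]methoxy}-5-bromo-3-methoxyphenyl]ethanone F1. SeO2 in pyridine should oxidise the acetyl group to the arylglyoxylic acid F2, which MeI/K2CO3 converts into the methyl arylglyoxylate F3. Condensation with TsNHNH2 gives the tosylhydrazone F4, and DBU in CH2Cl2 (Bamford–Stevens conditions) the methyl aryldiazoacetate F5. The chiral dirhodium carboxylate Rh2(R-PTTL)4 (dirhodium tetrakis[N-phthaloyl-(R)-tert-leucinate]) or its antipode, whichever gives 2S,3R, in toluene at −60 °C should then insert the carbenoid into the benzylic C–H bond of the ether; this reaction type is known to give cis-2-aryl-2,3-dihydrobenzofuran-3-carboxylates under kinetic control, that is 11.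

Step 4 (diazo transfer). What may go wrong: β-elimination of the ring B phenoxide from the C3 enolate (opening to the chalcone) and reclosure, which destroys or racemises C2; incomplete C-acylation. Fallback (no metal enolate), setting out from flavanone 6 and returning at diazo ketone 8: heating 6 with Me2NCH(OMe)2 should give the 3-[(dimethylamino)methylidene]flavanone F6, and treatment with 4-acetamidobenzenesulfonyl azide in MeCN at rt (azide cycloaddition to the enaminone, then cycloreversion with loss of the N-sulfonylformamidine) is a known entry to 2-diazo ketones.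

Step 14 (silane reduction of the coupled lactol). What may go wrong: BF3 ionises the benzylic C–O bonds (C6–O7 of the furofuran, C2–O1 of the cis-dihydrobenzofuran), which epimerises the endo or cis centres or lets the silane open the rings; partial loss of the silyl ether (harmless, since step 15 removes it); hydride delivery to the concave face. Fallback (no carbocation), setting out from lactol 25 and returning at 26: the open hydroxy ketone form of 25 would be reduced with NaBH4/CeCl3 (MeOH, −78 °C) to the diol F7, in which the (S)-carbinol is needed; the epimer would be reoxidised with MnO2 to 25 and recycled. Mitsunobu cyclodehydration (PPh3, DIAD, THF) activates the primary alcohol, so the benzylic oxygen closes the ring by SN2 at CH2 with retention at the carbinol carbon.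

**Further compounds**
F1 | step 5 | 1-[2-{[4-(benzyloxy)-3-methoxyphenyl]methoxy}-5-bromo-3-methoxyphenyl]ethanone | CC(=O)c1cc(Br)cc(OC)c1OCc1ccc(OCc2ccccc2)c(OC)c1
F2 | step 5 | 2-[2-{[4-(benzyloxy)-3-methoxyphenyl]methoxy}-5-bromo-3-methoxyphenyl]-2-oxoacetic acid | OC(=O)C(=O)c1cc(Br)cc(OC)c1OCc1ccc(OCc2ccccc2)c(OC)c1
F3 | step 5 | methyl 2-[2-{[4-(benzyloxy)-3-methoxyphenyl]methoxy}-5-bromo-3-methoxyphenyl]-2-oxoacetate | COC(=O)C(=O)c1cc(Br)cc(OC)c1OCc1ccc(OCc2ccccc2)c(OC)c1
F4 | step 5 | methyl 2-[2-{[4-(benzyloxy)-3-methoxyphenyl]methoxy}-5-bromo-3-methoxyphenyl]-2-(tosylhydrazinylidene)acetate | COC(=O)C(=NNS(=O)(=O)c1ccc(C)cc1)c1cc(Br)cc(OC)c1OCc1ccc(OCc2ccccc2)c(OC)c1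
F5 | step 5 | methyl 2-[2-{[4-(benzyloxy)-3-methoxyphenyl]methoxy}-5-bromo-3-methoxyphenyl]-2-diazoacetate | COC(=O)C(=[N+]=[N-])c1cc(Br)cc(OC)c1OCc1ccc(OCc2ccccc2)c(OC)c1
F6 | step 4 | (2R)-2-[4-(benzyloxy)-3-methoxyphenyl]-6-bromo-3-[(dimethylamino)methylidene]-8-methoxy-2,3-dihydro-4H-chromen-4-one (C2 spatially as in 6) | COc1cc(Br)cc2C(=O)C(=CN(C)C)[C@@H](c3ccc(OCc4ccccc4)c(OC)c3)Oc12
F7 | step 14 | (S)-[(2S,3S)-2-[4-(benzyloxy)-3-methoxyphenyl]-3-{[(tert-butyldimethylsilyl)oxy]methyl}-7-methoxy-2,3-dihydro-1-benzofuran-5-yl]{(3S,4S,5S)-5-[4-(benzyloxy)-3-methoxyphenyl]-4-(hydroxymethyl)oxolan-3-yl}methanol (descriptors in the name are indicative; the SMILES defines the configuration) | COc1cc([C@H]2OC[C@@H]([C@H](O)c3cc(OC)c4c(c3)[C@@H](CO[Si](C)(C)C(C)(C)C)[C@@H](c3ccc(OCc5ccccc5)c(OC)c3)O4)[C@H]2CO)ccc1OCc1ccccc1
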